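## Retrosynthetic overview

- **Feature.** In target 18 the tetrahydrofuran ring (O1, C2, C3, C4, C5) carries the same 3-hydroxy-4-methoxyphenyl group on C2 and on the ketone carbon attached to C4. The chain C2–C3–C4–C(=O), with CH2OH on C3 and C5H2–O1 on C4, is a 2,3-bis(hydroxymethyl)succinic acid skeleton, and its C3/C4-cis form (the C4 epimer of 18) has a twofold axis.
- **Endgame.** C4 (base, through the enolate, step 7) and C2 (acid, through the benzylic cation, step 8) are both equilibrated trans to the fixed C3. The O1–C2 bond comes from mono-deoxygenation of one hemiketal of the twofold-symmetric diketo diol 14 (step 6).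
- **Key disconnection.** The C2–aryl and ketone carbon–aryl bonds are made together by single addition of aryl-cerium 12 (from bromide 10 through aryllithium 11) to each carbonyl of bis-lactone 8 (step 5).
- **Precursor.** 8 comes from imide 4 by oxidative enolate homocoupling (C3–C4 bond, both stereocentres set by the oxazolidinone auxiliary), then hydrogenolysis with double lactonisation (steps 1–3).
- **Ring order.** The two γ-lactone rings close together in step 3 and persist as hemiketal rings in 13. One is fixed as the tetrahydrofuran of 18 in step 6; the other opens to the hydroxy ketone.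

Key step: step 5

Remark on the chemistry: C2 of 15, 16 and 17 is drawn as expected for hydride delivery to the convex face of the bicyclic oxocarbenium ion. If the other C2 epimer forms instead, steps 7 and 8 take it to the same target, because C2 is equilibrated in step 8.

## Route

Step 1
Reactants: 1 3-(benzyloxy)propanoic acid; 2 (4R)-4-benzyl-1,3-oxazolidin-2-one
Product: 4 (4R)-4-benzyl-3-[3-(benzyloxy)propanoyl]-1,3-oxazolidin-2-one, via mixed pivalic anhydride 3 (not isolated)
Conditions: PivCl, Et3N, THF, −20 °C; then LiCl, 2, −20 °C → rt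
Reagents that add atoms: none
Why: N-acylation of the oxazolidinone through the mixed pivalic anhydride with LiCl/Et3N activation is a standard mild protocol that needs no strong base, so the 3-benzyloxy acyl group is not exposed to β-elimination.

Step 2
Reactants: 4 (4R)-4-benzyl-3-[3-(benzyloxy)propanoyl]-1,3-oxazolidin-2-one (two molecules)
Product: 6 (2R,3R)-1,4-bis[(4R)-4-benzyl-2-oxo-1,3-oxazolidin-3-yl]-2,3-bis[(benzyloxy)methyl]butane-1,4-dione, via trichlorotitanium Z-enolate 5 (not isolated)
Conditions: TiCl4 (1.1 equiv), i-Pr2NEt (1.15 equiv), CH2Cl2, −78 °C, 1 h; then −78 → 20 °C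
Reagents that add atoms: none
Why: Oxidative homocoupling of an N-acyl oxazolidinone enolate: soft enolisation gives the chelated Z-enolate 5 of tetravalent titanium, which on warming should undergo homolysis to trivalent titanium and an imide-stabilised α-carbonyl radical that dimerises, each new bond forming on the face away from the auxiliary benzyl group so that both centres become R and the dimer is twofold-symmetric; no alkali enolate is present, which should hold back loss of benzyloxide.

Step 3
Reactants: 6 (2R,3R)-1,4-bis[(4R)-4-benzyl-2-oxo-1,3-oxazolidin-3-yl]-2,3-bis[(benzyloxy)methyl]butane-1,4-dione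
Product: 8 (1R,5R)-3,7-dioxabicyclo[3.3.0]octane-2,6-dione, via diol bis-imide 7 (not isolated)
Conditions: H2 (1 atm), 10% Pd/C, EtOAc, rt; then TsOH·H2O (5 mol%), 40 °C
Reagents that add atoms: none
Why: Hydrogenolysis of the two benzyl ethers frees the primary hydroxyls, each of which attacks the distal exocyclic imide carbonyl (5-exo-trig transacylation) with loss of the oxazolidinone; only the (R,R) diastereomer can close both γ-lactones to the cis-fused bicycle, and no stereocentre is touched.

Step 4
Reactants: 9 5-bromo-2-methoxyphenol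
Product: 10 (5-bromo-2-methoxyphenoxy)(tert-butyl)dimethylsilane
Conditions: TBSCl, imidazole, DMF, rt
Reagents that add atoms: tert-butyldimethylsilyl chloride, CC(C)(C)[Si](C)(C)Cl
Why: Standard silylation of a phenol; the silyl ether is inert to Br/Li exchange and to the Lewis acid of step 6, and it is removed by the same base that epimerises C4 in step 7.

Step 5
Reactants: 8 (1R,5R)-3,7-dioxabicyclo[3.3.0]octane-2,6-dione; 10 (5-bromo-2-methoxyphenoxy)(tert-butyl)dimethylsilane
Product: 14 (2R,3R)-1,4-bis{3-[(tert-butyldimethylsilyl)oxy]-4-methoxyphenyl}-2,3-bis(hydroxymethyl)butane-1,4-dione, via aryllithium 11 (not isolated), via aryl-cerium dichloride 12 (not isolated), via bis-hemiketal 13 (not isolated)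
Conditions: 10 (2.4 equiv), n-BuLi (2.4 equiv), THF, −78 °C; CeCl3 (anhydrous, 2.5 equiv), THF, −78 °C, 1 h; 8 (1.0 equiv), THF, −78 °C; sat. aq. NH4Cl, −78 °C
Reagents that add atoms: none
Why: Br/Li exchange on 10 gives 11, which is transmetallated to the weakly basic aryl-cerium 12; one aryl group then adds to each of the two homotopic γ-lactone carbonyls of 8 to give a tetrahedral cerium lactolate that does not collapse at −78 °C, so no ketone exists before the cold quench and a second addition is shut off. The closest known reaction is the single addition of aryllithium and organocerium reagents to γ-lactones to give lactols, as used for C-aryl glycosides and furofuran lignans; here it is run in two directions on one molecule. No ring is closed for good: protonation gives bis-hemiketal 13, in which both five-membered rings of 8 survive, and each opens reversibly (retro 5-exo-trig addition of a primary hydroxyl to an aryl ketone) towards the diketo diol 14, which is carried on as the equilibrium mixture. No lasting stereocentre is formed (the hemiketal carbons are labile), and the two ring-fusion centres of 8 are carried over unchanged. The step needs mono-addition at each carbonyl and no enolisation; the first is secured by the stability of the tetrahedral adducts at low temperature and the identity of the two sites, the second by the low basicity of the cerium reagent and by the cis-fused bicycle, in which the bridgehead C–H and the β C–O bond are poorly aligned for enolisation and E1cB opening. The aryl silyl and methyl ethers are inert to all three organometallic species at −78 °C.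

Step 6
Reactants: 14 (2R,3R)-1,4-bis{3-[(tert-butyldimethylsilyl)oxy]-4-methoxyphenyl}-2,3-bis(hydroxymethyl)butane-1,4-dione
Product: 15 {(2R,3R,4R)-2-{3-[(tert-butyldimethylsilyl)oxy]-4-methoxyphenyl}-3-(hydroxymethyl)tetrahydrofuran-4-yl}{3-[(tert-butyldimethylsilyl)oxy]-4-methoxyphenyl}methanone (all-cis; ring numbering of the target)
Conditions: Et3SiH (1.0 equiv), BF3·OEt2 (2.0 equiv), CH2Cl2, −78 → −50 °C; sat. aq. NaHCO3 at −78 °C; recovered 14 resubmitted
Reagents that add atoms: none
Why: Ionic hydrogenation of a hemiketal: BF3·OEt2 ionises one of the two homotopic hemiketals to a 2-aryl oxocarbenium ion that takes hydride from Et3SiH (known for aryl lactols), most likely on the convex face of the cis-fused bicycle so that the C2 aryl group ends up cis to the C3 hydroxymethyl, while the limiting amount of silane and the crowding that a second concave aryl group would cause should hold the reaction at the mono stage; C2 is not relied on because step 8 equilibrates it.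

Step 7
Reactants: 15 (all-cis mono-tetrahydrofuran bis-silyl ether)
Product: 17 [(2R,3R,4S)-2-(3-hydroxy-4-methoxyphenyl)-3-(hydroxymethyl)tetrahydrofuran-4-yl](3-hydroxy-4-methoxyphenyl)methanone, via all-cis bis-phenol 16 (not isolated)
Conditions: K2CO3 (3 equiv), MeOH, 0 °C → rt
Reagents that add atoms: none
Why: Carbonate in methanol cleaves the two phenolic silyl ethers by methanolysis and equilibrates C4 through the ketone enolate (both known); the epimer with the aroyl group trans to the C3 hydroxymethyl should be favoured because the cis,cis crowding is relieved, and C3 cannot epimerise because it is not alpha to a carbonyl.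

Step 8
Reactants: 17 [(2R,3R,4S)-2-(3-hydroxy-4-methoxyphenyl)-3-(hydroxymethyl)tetrahydrofuran-4-yl](3-hydroxy-4-methoxyphenyl)methanone
Product: 18 [(2S,3R,4S)-2-(3-hydroxy-4-methoxyphenyl)-3-(hydroxymethyl)tetrahydrofuran-4-yl](3-hydroxy-4-methoxyphenyl)methanone (CNP0234761.1)
Conditions: BF3·OEt2 (1.0 equiv), CH2Cl2 (0.01 M), −20 → 0 °C
Reagents that add atoms: none
Why: The Lewis acid reversibly ionises the benzylic C2–O1 bond to a 4-methoxybenzyl-type cation that is reclosed by the C5 hydroxyl to the five-membered ring, a known epimerisation of 2-aryltetrahydrofuran and furofuran lignans, so C2 comes under thermodynamic control and the aryl group should settle trans to the C3 hydroxymethyl, giving the all-trans target; the ketone binds BF3 and so deactivates its own ring towards Friedel–Crafts attack by the cation.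

## Compound list

1 | 3-(benzyloxy)propanoic acid | OC(=O)CCOCc1ccccc1 | starting material
2 | (4R)-4-benzyl-1,3-oxazolidin-2-one | O=C1N[C@H](Cc2ccccc2)CO1 | starting material
3 | 3-(benzyloxy)propanoic pivalic anhydride | CC(C)(C)C(=O)OC(=O)CCOCc1ccccc1 | intermediate (not isolated)
4 | (4R)-4-benzyl-3-[3-(benzyloxy)propanoyl]-1,3-oxazolidin-2-one | O=C(CCOCc1ccccc1)N1[C@H](Cc2ccccc2)COC1=O | intermediate
5 | trichlorotitanium Z-enolate of 4 | Cl[Ti](Cl)(Cl)O/C(=C\COCc1ccccc1)N1[C@H](Cc2ccccc2)COC1=O | intermediate (not isolated)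
6 | (2R,3R)-1,4-bis[(4R)-4-benzyl-2-oxo-1,3-oxazolidin-3-yl]-2,3-bis[(benzyloxy)methyl]butane-1,4-dione | O=C([C@@H](COCc1ccccc1)[C@H](COCc1ccccc1)C(=O)N1[C@H](Cc2ccccc2)COC1=O)N1[C@H](Cc2ccccc2)COC1=O | intermediate
7 | (2R,3R)-1,4-bis[(4R)-4-benzyl-2-oxo-1,3-oxazolidin-3-yl]-2,3-bis(hydroxymethyl)butane-1,4-dione | O=C([C@@H](CO)[C@H](CO)C(=O)N1[C@H](Cc2ccccc2)COC1=O)N1[C@H](Cc2ccccc2)COC1=O | intermediate (not isolated)
8 | (1R,5R)-3,7-dioxabicyclo[3.3.0]octane-2,6-dione | O=C1OC[C@H]2[C@@H]1COC2=O | intermediate
9 | 5-bromo-2-methoxyphenol | COc1ccc(Br)cc1O | starting material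
10 | (5-bromo-2-methoxyphenoxy)(tert-butyl)dimethylsilane | COc1ccc(Br)cc1O[Si](C)(C)C(C)(C)C | intermediate
11 | 3-[(tert-butyldimethylsilyl)oxy]-4-methoxyphenyllithium | [Li]c1ccc(OC)c(O[Si](C)(C)C(C)(C)C)c1 | intermediate (not isolated)
12 | {3-[(tert-butyldimethylsilyl)oxy]-4-methoxyphenyl}cerium dichloride | Cl[Ce](Cl)c1ccc(OC)c(O[Si](C)(C)C(C)(C)C)c1 | intermediate (not isolated)
13 | (1R,5R)-2,6-bis{3-[(tert-butyldimethylsilyl)oxy]-4-methoxyphenyl}-3,7-dioxabicyclo[3.3.0]octane-2,6-diol (bis-hemiketal, C2 and C6 not fixed) | OC1(c3ccc(OC)c(O[Si](C)(C)C(C)(C)C)c3)OC[C@H]2[C@@H]1COC2(O)c1ccc(OC)c(O[Si](C)(C)C(C)(C)C)c1 | intermediate (not isolated)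
14 | (2R,3R)-1,4-bis{3-[(tert-butyldimethylsilyl)oxy]-4-methoxyphenyl}-2,3-bis(hydroxymethyl)butane-1,4-dione | O=C(c1ccc(OC)c(O[Si](C)(C)C(C)(C)C)c1)[C@@H](CO)[C@H](CO)C(=O)c1ccc(OC)c(O[Si](C)(C)C(C)(C)C)c1 | intermediate
15 | {(2R,3R,4R)-2-{3-[(tert-butyldimethylsilyl)oxy]-4-methoxyphenyl}-3-(hydroxymethyl)tetrahydrofuran-4-yl}{3-[(tert-butyldimethylsilyl)oxy]-4-methoxyphenyl}methanone | COc1ccc(C(=O)[C@H]2CO[C@@H](c3ccc(OC)c(O[Si](C)(C)C(C)(C)C)c3)[C@H]2CO)cc1O[Si](C)(C)C(C)(C)C | intermediate
16 | [(2R,3R,4R)-2-(3-hydroxy-4-methoxyphenyl)-3-(hydroxymethyl)tetrahydrofuran-4-yl](3-hydroxy-4-methoxyphenyl)methanone | COc1ccc(C(=O)[C@H]2CO[C@@H](c3ccc(OC)c(O)c3)[C@H]2CO)cc1O | intermediate (not isolated)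
17 | [(2R,3R,4S)-2-(3-hydroxy-4-methoxyphenyl)-3-(hydroxymethyl)tetrahydrofuran-4-yl](3-hydroxy-4-methoxyphenyl)methanone | COc1ccc(C(=O)[C@@H]2CO[C@@H](c3ccc(OC)c(O)c3)[C@H]2CO)cc1O | intermediate
18 | [(2S,3R,4S)-2-(3-hydroxy-4-methoxyphenyl)-3-(hydroxymethyl)tetrahydrofuran-4-yl](3-hydroxy-4-methoxyphenyl)methanone | COc1ccc(C(=O)[C@@H]2CO[C@H](c3ccc(OC)c(O)c3)[C@H]2CO)cc1O | target

## Step count and risks

Total step count: 8. Longest linear sequence: 7 steps (steps 1, 2, 3, 5, 6, 7, 8).

**Step 2 (oxidative homocoupling).** The enolate may lose benzyloxide (β-elimination to the N-acryloyl imide) faster than it is oxidised, or the radical recombination may not be fully face-selective, so that the unsymmetrical (2R,3S) dimer builds up. The fallback replaces radical dimerisation by two-electron enolate alkylation on a preformed C3–C4 bond, with enolates that carry no β-leaving group. It sets out from 2 and comes back at 8.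
- N-acylation of 2 (n-BuLi, THF, −78 °C; succinyl chloride, 0.5 equiv) should give 1,4-bis[(4R)-4-benzyl-2-oxo-1,3-oxazolidin-3-yl]butane-1,4-dione F1.
- Double soft enolisation (TiCl4, i-Pr2NEt, CH2Cl2, 0 °C) and alkylation with trimethyl orthoformate should give the (2S,3S)-bis(dimethoxymethyl) bis-imide F2, each centre set by attack on the chelated Z-enolate face away from the auxiliary benzyl group.
- Reductive removal of the auxiliary (LiBH4, MeOH, THF, 0 °C) should give (2R,3R)-2,3-bis(dimethoxymethyl)butane-1,4-diol F3.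
- Aqueous acid (1 M HCl, THF, rt) should close it to (1R,5R)-3,7-dioxabicyclo[3.3.0]octane-2,6-diol F4.
- Oxidation (TEMPO cat., PhI(OAc)2, CH2Cl2) gives 8.
- Here the imide carbonyl becomes the CH2–O carbon and the formyl equivalent becomes the lactone carbonyl, which is why the same (R)-auxiliary leads to the same (1R,5R) enantiomer.

**Step 5 (twofold aryl addition).** The aryl-metal may abstract a proton at a ring-fusion carbon, with β-elimination opening of the neighbouring lactone, or the first tetrahedral adduct may collapse and take a second aryl group. The fallback keeps the same two aryl–carbonyl bonds but makes them by the Weinreb ketone synthesis on an opened, protected substrate. It sets out from 8 and comes back at 14.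
- Aminolysis of both lactones (AlMe3, MeNHOMe·HCl, CH2Cl2, 0 °C → rt) should give (2R,3R)-2,3-bis(hydroxymethyl)-N1,N4-dimethoxy-N1,N4-dimethylbutanediamide F5.
- Immediate silylation (TESCl, imidazole, DMF, 0 °C) should give the bis(triethylsilyl) ether F6.
- Addition of 11 (2.4 equiv, THF, −78 °C), which stops at the chelated tetrahedral stage, should give the bis(triethylsilyl) ether of the diketone F7.
- AcOH–THF–H2O at rt removes the two alkyl silyl ethers, leaves the aryl silyl ethers and gives 14.

**Step 6 (mono-deoxygenation).** The second hemiketal may be reduced as fast as the first (double deoxygenation to the furofuran), or the benzylic C2–O1 bond of the product may itself be reduced, so that the mono-deoxygenated compound does not accumulate. The fallback differentiates the two hydroxyls before reduction, so that only one ketone can form an oxocarbenium ion. It sets out from 14 and comes back at 15.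
- Mono-silylation (TBSCl 1.0 equiv, imidazole, CH2Cl2, 0 °C; unreacted 14 recycled) should give the mono(tert-butyldimethylsilyl) ether F8.
- Ionic hydrogenation with excess silane (Et3SiH, BF3·OEt2, CH2Cl2, −78 °C) should give the silylated mono-tetrahydrofuran F9, drawn with the C2 configuration of 15; either C2 epimer converges in step 8.
- AcOH–THF–H2O at rt cleaves only the primary silyl ether and gives 15.

## Further compounds

F1 | step 2 | 1,4-bis[(4R)-4-benzyl-2-oxo-1,3-oxazolidin-3-yl]butane-1,4-dione | O=C(CCC(=O)N1[C@H](Cc2ccccc2)COC1=O)N1[C@H](Cc2ccccc2)COC1=O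
F2 | step 2 | (2S,3S)-1,4-bis[(4R)-4-benzyl-2-oxo-1,3-oxazolidin-3-yl]-2,3-bis(dimethoxymethyl)butane-1,4-dione | O=C([C@H](C(OC)OC)[C@@H](C(OC)OC)C(=O)N1[C@H](Cc2ccccc2)COC1=O)N1[C@H](Cc2ccccc2)COC1=O
F3 | step 2 | (2R,3R)-2,3-bis(dimethoxymethyl)butane-1,4-diol | OC[C@H](C(OC)OC)[C@@H](C(OC)OC)CO
F4 | step 2 | (1R,5R)-3,7-dioxabicyclo[3.3.0]octane-2,6-diol | OC1OC[C@H]2[C@@H]1COC2O
F5 | step 5 | (2R,3R)-2,3-bis(hydroxymethyl)-N1,N4-dimethoxy-N1,N4-dimethylbutanediamide | CON(C)C(=O)[C@@H](CO)[C@H](CO)C(=O)N(C)OC
F6 | step 5 | (2R,3R)-N1,N4-dimethoxy-N1,N4-dimethyl-2,3-bis{[(triethylsilyl)oxy]methyl}butanediamide | CON(C)C(=O)[C@@H](CO[Si](CC)(CC)CC)[C@H](CO[Si](CC)(CC)CC)C(=O)N(C)OC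
F7 | step 5 | (2R,3R)-1,4-bis{3-[(tert-butyldimethylsilyl)oxy]-4-methoxyphenyl}-2,3-bis{[(triethylsilyl)oxy]methyl}butane-1,4-dione | O=C(c1ccc(OC)c(O[Si](C)(C)C(C)(C)C)c1)[C@@H](CO[Si](CC)(CC)CC)[C@H](CO[Si](CC)(CC)CC)C(=O)c1ccc(OC)c(O[Si](C)(C)C(C)(C)C)c1
F8 | step 6 | (2R,3R)-1,4-bis{3-[(tert-butyldimethylsilyl)oxy]-4-methoxyphenyl}-2-{[(tert-butyldimethylsilyl)oxy]methyl}-3-(hydroxymethyl)butane-1,4-dione | O=C(c1ccc(OC)c(O[Si](C)(C)C(C)(C)C)c1)[C@@H](CO[Si](C)(C)C(C)(C)C)[C@H](CO)C(=O)c1ccc(OC)c(O[Si](C)(C)C(C)(C)C)c1
F9 | step 6 | {(2R,3R,4R)-2-{3-[(tert-butyldimethylsilyl)oxy]-4-methoxyphenyl}-3-{[(tert-butyldimethylsilyl)oxy]methyl}tetrahydrofuran-4-yl}{3-[(tert-butyldimethylsilyl)oxy]-4-methoxyphenyl}methanone | COc1ccc(C(=O)[C@H]2CO[C@@H](c3ccc(OC)c(O[Si](C)(C)C(C)(C)C)c3)[C@H]2CO[Si](C)(C)C(C)(C)C)cc1O[Si](C)(C)C(C)(C)C
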